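A single step that slows as Xa and Xb are consumed cannot make the Xc peak grow faster late in a run, yet in Sunday's flask the Xc readings gained 3 percentage points between 12.0 min and 25.0 min and then, faster per minute, 18 points between 40.0 min and 60.0 min.

| flask | Xa | Xb | remark | time |
|---|---|---|---|---|
| Thursday's | 19 mM | 9.9 mM | run made earlier |  |
| Friday's | 19 mM | 24 mM | run made earlier |  |
| Sunday's | 19 mM | 69 mM | run made earlier |  |
| autumn | 19 mM | 8.00 mM |  | 2.0 h |
| midnight | 19 mM | 15.0 mM |  | 2.0 h |
| dusk | 19 mM | 30.0 mM |  | 2.0 h |
| winter | 19 mM | 60.0 mM |  | 2.0 h |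

| run | time / min | Xc / % | Xa / % |
|---|---|---|---|
| Thursday's | 5.00 | 1 | 97 |
| Thursday's | 10.0 | 1 | 101 |
| Thursday's | 15.0 | 5 | 99 |
| Thursday's | 30.0 | 0 | 97 |
| Thursday's | 60.0 | 0 | 102 |
| Friday's | 12.0 | 0 | 101 |
| Friday's | 25.0 | 0 | 95 |
| Friday's | 40.0 | 4 | 97 |
| Friday's | 50.0 | 4 | 94 |
| Friday's | 60.0 | 6 | 100 |
| Sunday's | 12.0 | 1 | 99 |
| Sunday's | 25.0 | 4 | 96 |
| Sunday's | 40.0 | 6 | 87 |
| Sunday's | 50.0 | 17 | 84 |
| Sunday's | 60.0 | 24 | 74 |

(readings scatter by 2 percentage points)

* amount of Xc at the end, in percent of the Xa charged for autumn, midnight, dusk, winter, in this order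
* how the row runs (falls, then rises / falls all the way / rises, then falls / rises all the way / hardly changes)

- the numbers in the tables scatter by 2 percentage points (one standard deviation)
- "hardly changes" means that all values lie within two and a half points (for a concentration: within two and a half percent of the largest)

Two chemists dispute this. The first holds to one plain step, Xa + Xb → Xc, with a straight line in time and in Xb, and trusts the early reading of Sunday's flask, 4 % at 25.0 min; scaled by charge and time, this gives 2.23 % for autumn and 16.7 % for winter.

The second, whose reckoning I commit to, adds a step in which Xc speeds its own formation (autocatalysis), with both steps carrying the factor Xa·Xb. In this view the self-fed rate over the plain rate is y/y*, where y is Xc as a fraction of the Xa charged and y* is the handover level, the Xc level at which the two rates are equal, the same at any Xb for this one Xa charge of 19 mM. While Xa and Xb stay near their charge, y = y*(exp(gt) − 1), with g proportional to Xb. Sunday's readings at 25.0 min and 50.0 min, though Xa already reads 84 % at the later one, then give, as rough readings with their scatter, g = 0.0471 /min and y* = 1.78 %.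

Letting Xa run down while Xb is held at its charge gives (y + y*)/(1 − y) = y*·exp(g(1 + y*)t), and scaling g by the Xb charge gives 1.63 %, 4.18 %, 16.4 % and 72.2 % for the four flasks in order.

The forecast, which also reads that “the runs show an induction period” but reckons by another road and gets other numbers than mine, gives 3 %, 9 %, 25 % and 60 %, so that the row rises all the way.

The simulation gives 1.81 %, 4.60 %, 17.2 % and 68.2 %, so the row rises all the way, near the second chemist's figures, with winter at 4.08 times the first chemist's figure.

    Xa + Xb → Xc (k = 2.30 × 10⁻⁴ /M/s)
    Xa + Xb + Xc → 2 Xc (k = 0.610 /M²/s)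

Autumn is the region of the first chemist's view: there Xa + Xb → Xc had half of its turnover up to the asked time done by 0.985 h, and at 0.985 h it took Xa with a half-life of 110 h, shorter than the 12 d of the step with Xc, while Xc went from 0.775 % at 1.00 h to 1.81 % at 2.00 h, beside y* of 1.78 %. In winter Xc stood at 17.9 % at 1.00 h, ten times y*, and the step with Xc ran on while Xb held 78.4 % of its own charge and Xa fell to 31.8 % at 2.00 h.

The numbers in the tables stem from a simulated flask with constants of no real substance; scatter was added.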